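## Analysis of the target

The target (21) is a 4→6-linked flavan-3-ol dimer. Its upper unit is a 5-deoxyflavan-3-ol (ring A with only the C7 hydroxyl, pyran ring C, pyrogallol ring B at C2) and is bonded from C4 to C6 of a lower (+)-gallocatechin unit (benzo ring D, pyran ring F, pyrogallol ring E). The upper unit is (2R,3S,4R): the ring B aryl at C2 and the C3 hydroxyl are trans, the C3 hydroxyl and the ring D aryl at C4 are cis, so the two aryl groups lie on opposite faces of ring C. The lower unit is (2R,3S), trans, exactly as in natural (+)-gallocatechin, and is insulated from the upper triad by ring D. There are nine phenols (six in two air- and base-sensitive pyrogallol rings), two secondary alcohols, and acid-labile benzylic bonds (both C2–O1 bonds and the C4–C6(D) bond), so the free polyphenol should appear only in the last step and under neutral conditions. The hard points are the interflavan bond at C6 of ring D (C8 is the inherently more reactive carbon), the 3,4-cis relation (not the one favoured when a flavan-4-yl cation is trapped), and the missing C5 oxygen on ring A, which makes such a cation hard to reach at all. The strategy rests on one feature of ring A: C4a is ortho to the O1 oxygen and para to the C7 oxygen, so O1–C8a–C4a is the O,C-nucleophilic pair of a resorcinol monoether. Opposite it, C4–C3–C2 is a three-carbon chain at the enal oxidation level whose β-carbon (C4) can already be bonded to C6 of ring D.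

## Retrosynthetic reasoning

**Deprotection.** Target 21 is traced to 20, in which all nine phenols and the lower C3 hydroxyl are benzyl ethers and C8 of ring D carries bromine. Ten O–benzyl bonds and the C–Br bond are then cut by hydrogen in one neutral step. The free upper C3 hydroxyl of 20 comes from pivalate 19; the ester is there because it is needed one step earlier as a stereodirecting group.

**C2–ring B bond.** In 19 the bond from C2 to ring B is cut. C2 is at the acetal oxidation level, so it can be an oxocarbenium carbon. The ring B carbon is meta to two oxygens, so it cannot be a Friedel–Crafts nucleophile and must arrive as an organometallic, arylzinc 18. The electrophile is bromide 13. Its C3 pivalate should bridge to C2 on the face of the C3 oxygen, so the aryl group must enter trans to C3–O, which is also the face away from the C4 aryl. Bromide 13 comes from bis-pivalate 12 and that from diol 11. Arylzinc 18 comes from bromide 16, made from 15 and 14.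

**C3–O bond.** Diol 11 is traced through 10 to lactol 9 by removing the C3 oxygen. C3 is the α-carbon of the aldehyde that 9 masks, so enamine catalysis on the open form can oxygenate it. The C3 oxygen must end up cis to the C4 aryl, which is the opposite of what steric control on the closed ring would give. An external chiral amino-acid catalyst acting on the open chain is therefore used.

**Key disconnection.** In 9 the C4–C4a bond and the O1–C2 bond are cut together. This gives phenol 8, which supplies C4a and O1, and enal 7, which supplies C4, C3 and C2 and already carries ring D on its β-carbon. The interflavan connectivity is thus never made by an intermolecular coupling at a flavan C4; it is present in 7 from the start. The forward reaction has to form the C–C bond with control of C4 and close ring C.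

**Enal and lower unit.** Enal 7 is cut at its C=C bond to aldehyde 5 and ylide 6. The formyl group of 5 goes back to C–H at C6 of ring D in 4. The bromine of 4 at C8 blocks the more reactive position and goes back to 3. Ethers 3 and 2 go back to gallocatechin 1, which brings both lower stereocentres.

## Alternatives that were turned down

**Alternative 1:** The two pyran ether bonds O1–C2, of ring C and of ring F, are cut together. The nona-O-benzyl ether A1 of the target then goes back to the open-chain bis-epoxide A2, with free phenols on rings A and D and a trans-epoxide at each future C2–C3 pair.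
- Forward key step: under acid each phenol opens its own epoxide at the benzylic carbon with inversion, so both rings close in one operation and the epoxide oxygens become the two C3 hydroxyls.
- For: the endgame is the most convergent of all. No separate C3 oxygenation is needed. Trans-epoxide plus inversion gives 2,3-trans in both units. A1 is one hydrogenolysis from 21.
- Against: A2 must contain all five stereocentres by synthesis (two reagent-controlled epoxidations and the C4 diarylmethine), whereas the chosen route buys two of them in 1. Each closure competes with 5-exo attack at C3, which would give a dihydrobenzofuran. Benzylic activation by a 3,4,5-tris(benzyloxy)phenyl group is modest, because only the para oxygen donates. If the opening becomes cation-like, inversion degrades, and two such events multiply the loss.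
- Comparison: it is stronger on convergence and on installing C3–O. The chosen route offers fewer stereocentres to make, ring closure and the C4 centre in one catalytic step, and a closure (lactolisation) with no ring-size ambiguity. Its step count should be clearly lower than any route to A2.

**Alternative 2:** Only O1–C2 of the lower unit is cut. The substrate A4 already contains the protected upper unit, a free C8a phenol on ring D, the three-carbon chain with the lower C3 carbinol, and a ring E whose central hydroxyl is free. The carbinol carbon would come from a three-carbon epoxide bought as a single enantiomer.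
- Forward key step: Ag2O oxidises the 4-hydroxybenzyl group to the para-quinone methide A5; the ring D phenol adds to its exocyclic carbon, ring E rearomatises, and ring F closes to A3 with the aryl group trans to the hydroxyl.
- For: the closure is mild and close to neutral, with no leaving group or acid at C2. The addition is reversible, so the trans product can form under thermodynamic control.
- Against: it rebuilds ring F, which 1 delivers complete with both stereocentres. It does not address the real problems (the C4 centre, the 3,4-cis relation, the 4→6 bond), which must be solved before A4 exists. Ring E needs its central oxygen differentiated from its neighbours. The oxidant meets a free ring D phenol that is para to the C4 methine and ortho to the lower C4 methylene, so competing quinone methides could destroy the C4 centre.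
- Comparison: it is stronger on the mildness of its ring closure. The chosen route needs no such closure at all, uses one protecting-group type, and is much shorter.

**Alternative 3:** The aryl ether bond O1–C8a of ring C is cut. The substrate A7 is an open chain with a 2-bromo-4-(benzyloxy)phenyl group as ring A on C4, a benzyl ether at C3 and a free benzylic alcohol at C2. Its lower unit carries methoxymethyl and silyl ethers.
- Forward key step: CuI, 1,10-phenanthroline and Cs2CO3 couple the C2 alkoxide with the aryl bromide to give A6. The C2–O bond is not broken, so C2 is retained.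
- For: the ring-closing step touches no stereocentre and passes through no cation at C2 or C4. Intramolecular copper-mediated O-arylation to chromans is well established. On the reliability of the closure itself this alternative is stronger than the organocatalytic annulation.
- Against: all three contiguous centres, including the diarylmethine C4, must be built in an acyclic chain before closure. The bromide sits next to the bulky C4. A hot, basic medium puts the secondary benzylic alkoxide at risk of oxidation to the ketone. Three protecting-group classes force an endgame with acid, fluoride and hydrogen, and acid on a nearly free dimer endangers the interflavan bond.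
- Comparison: the chosen route accepts a less certain ring closure. In return it forms two bonds and a stereocentre in that step, sets C3 and C2 on a ring where relative control is simple, and ends with a single hydrogenolysis.

Key step: step 6

Remark on the chemistry (assumption): rings A, B, C belong to the upper unit and D, E, F to the lower one. Lactols 9–11, ester 12 and bromide 13 are handled as mixtures of C2 epimers, which is harmless because C2 is planarised in step 13. In the names, "Ar(D)" stands for the (2R,3S)-3,5,7-tris(benzyloxy)-8-bromo-2-[3,4,5-tris(benzyloxy)phenyl]chroman-6-yl group.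

## Route

Step 1
Reactants: 1 (+)-gallocatechin
Product: 2 (2R,3S)-5,7-bis(benzyloxy)-2-[3,4,5-tris(benzyloxy)phenyl]chroman-3-ol
Conditions: BnBr, K2CO3, DMF, 0 °C → rt, Ar
Reagents that add atoms: benzyl bromide, BrCc1ccccc1
Why: Williamson etherification of the five phenols with a carbonate base, which leaves the secondary alcohol alone; exclusion of air protects the pyrogallol ring until it is capped, and no stereocentre is touched.

Step 2
Reactants: 2 (2R,3S)-5,7-bis(benzyloxy)-2-[3,4,5-tris(benzyloxy)phenyl]chroman-3-ol
Product: 3 (2R,3S)-3,5,7-tris(benzyloxy)-2-[3,4,5-tris(benzyloxy)phenyl]chroman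
Conditions: NaH, BnBr, DMF, 0 °C → rt
Reagents that add atoms: benzyl bromide, BrCc1ccccc1
Why: Williamson etherification of the remaining secondary alcohol through its sodium alkoxide; with all phenols capped there is no quinone-methide pathway for epimerisation at C2.

Step 3
Reactants: 3 (2R,3S)-3,5,7-tris(benzyloxy)-2-[3,4,5-tris(benzyloxy)phenyl]chroman
Product: 4 (2R,3S)-3,5,7-tris(benzyloxy)-8-bromo-2-[3,4,5-tris(benzyloxy)phenyl]chroman
Conditions: NBS (1.0 equiv), CH2Cl2, −40 → 0 °C
Reagents that add atoms: N-bromosuccinimide, BrN1C(=O)CCC1=O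
Why: Electrophilic aromatic bromination; ring D is activated by three oxygens and reacts before ring E, and C8 (flanked by the ring oxygen and one ether) is less hindered than C6 (flanked by two benzyl ethers), so one equivalent should brominate C8 and block it.

Step 4
Reactants: 4 (2R,3S)-3,5,7-tris(benzyloxy)-8-bromo-2-[3,4,5-tris(benzyloxy)phenyl]chroman
Product: 5 (2R,3S)-3,5,7-tris(benzyloxy)-8-bromo-2-[3,4,5-tris(benzyloxy)phenyl]chroman-6-carbaldehyde
Conditions: POCl3, DMF, 0 → 70 °C; then H2O
Reagents that add atoms: N,N-dimethylformamide, CN(C)C=O; water, O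
Why: Vilsmeier–Haack formylation at C6, the only free position of ring D, which is ortho to two ether oxygens and para to the ring oxygen as in a phloroglucinol triether; benzyl ethers and the aryl bromide tolerate the chloroiminium reagent.

Step 5
Reactants: 5 (2R,3S)-3,5,7-tris(benzyloxy)-8-bromo-2-[3,4,5-tris(benzyloxy)phenyl]chroman-6-carbaldehyde; 6 (formylmethylene)triphenylphosphorane
Product: 7 (E)-3-[Ar(D)]prop-2-enal
Conditions: toluene, 90 °C
Reagents that add atoms: none
Why: Wittig olefination with a stabilised ylide, which should give the E-enal; a small excess of ylide and monitoring limit a second homologation of the product.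

Step 6
Reactants: 7 (E)-3-[Ar(D)]prop-2-enal; 8 3-(benzyloxy)phenol
Product: 9 (4R)-7-(benzyloxy)-4-[Ar(D)]chroman-2-ol (C2 epimers)
Conditions: (S)-2-[diphenyl(trimethylsilyloxy)methyl]pyrrolidine (20 mol %), PhCO2H (20 mol %), toluene, 25 → 40 °C
Reagents that add atoms: none
Why: Enal 7 condenses with the secondary amine to an E-configured, s-trans iminium ion, one face of which is covered by the diphenyl(trimethylsilyloxy)methyl group. Phenol 8, held by a hydrogen bond from its hydroxyl to the benzoate counter-ion, adds as a carbon nucleophile through the position ortho to OH and para to OBn (the future C4a) to the β-carbon from the open face, which forms the C4–C4a bond. The enamine so formed is protonated and hydrolysed, and the phenol oxygen then adds to the released aldehyde carbon in a 6-exo-trig closure that forms O1–C2 and ring C as lactol 9; this closure takes the product out of the iminium equilibria and drives the sequence forward. The closest known reaction type is the diarylprolinol silyl ether-catalysed Friedel–Crafts alkylation/hemiacetalisation of naphthols, sesamol and 3-alkoxyphenols with enals to 4-substituted chroman-2-ols. C4 is the only new stereocentre whose configuration matters and it is set by the catalyst: with the (S)-catalyst the aryl group should enter on the face that gives (4R), the lower-unit stereocentres being too remote to compete; C2 forms as an epimeric mixture that is removed later. The step needs C- over O-alkylation (an oxa-Michael adduct can revert), ortho over para attack (only the ortho adduct can lactolise, and the hydrogen bond to the acid co-catalyst presents the ortho carbon) and attack at the less hindered ortho carbon rather than the one between the two oxygens. The benzyl ethers and the aryl bromide are inert to the weakly acidic conditions.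

Step 7
Reactants: 9 (4R)-7-(benzyloxy)-4-[Ar(D)]chroman-2-ol
Product: 10 (3S,4R)-7-(benzyloxy)-4-[Ar(D)]-3-[(phenylamino)oxy]chroman-2-ol
Conditions: PhNO (1.2 equiv), D-proline (20 mol %), CHCl3, 4 °C
Reagents that add atoms: nitrosobenzene, O=Nc1ccccc1
Why: Proline-catalysed α-aminoxylation of the open hydroxy-aldehyde form of the lactol: the enamine attacks the nitroso oxygen, which is delivered by the carboxylic acid of the catalyst. L-Proline gives (R)-α-aminoxy aldehydes, so D-proline is used to set (3S), the oxygen cis to the C4 aryl, under catalyst control. Reclosure to the lactol shields the new α-centre from epimerisation.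

Step 8
Reactants: 10 (3S,4R)-7-(benzyloxy)-4-[Ar(D)]-3-[(phenylamino)oxy]chroman-2-ol
Product: 11 (3S,4R)-7-(benzyloxy)-4-[Ar(D)]chroman-2,3-diol
Conditions: Zn, AcOH, THF, rt
Reagents that add atoms: none
Why: Reductive cleavage of the weak N–O bond by zinc in acetic acid; lactol, aryl bromide and benzyl ethers are not reduced, and an acidic wash removes aniline and returns any N,O-acetal to the lactol.

Step 9
Reactants: 11 (3S,4R)-7-(benzyloxy)-4-[Ar(D)]chroman-2,3-diol
Product: 12 (3S,4R)-7-(benzyloxy)-4-[Ar(D)]chroman-2,3-diyl bis(2,2-dimethylpropanoate)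
Conditions: PivCl, pyridine, DMAP (cat.), CH2Cl2, 0 → 40 °C
Reagents that add atoms: pivaloyl chloride, CC(C)(C)C(Cl)=O
Why: Acylation of the lactol and the C3 hydroxyl; the pivalate at C3 is chosen as a participating group whose hindered carbonyl carbon resists attack by an organometallic.

Step 10
Reactants: 12 (3S,4R)-7-(benzyloxy)-4-[Ar(D)]chroman-2,3-diyl bis(2,2-dimethylpropanoate)
Product: 13 (3S,4R)-7-(benzyloxy)-2-bromo-4-[Ar(D)]chroman-3-yl 2,2-dimethylpropanoate (used crude)
Conditions: TMSBr, CH2Cl2, 0 °C → rt; evaporate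
Reagents that add atoms: bromotrimethylsilane, C[Si](C)(C)Br
Why: Exchange of an anomeric ester for bromide, as in the preparation of glycosyl bromides from 1-O-acyl sugars; only the acetal-type C2 ester ionises (assisted by the C3 pivalate), while the C3 ester and the benzyl ethers stay intact at this temperature.

Step 11
Reactants: 14 5-bromo-1,2,3-trimethoxybenzene
Product: 15 5-bromobenzene-1,2,3-triol
Conditions: BBr3, CH2Cl2, −78 °C → rt; then H2O
Reagents that add atoms: none
Why: Lewis-acid cleavage of the three aryl methyl ethers; the aryl bromide is unaffected.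

Step 12
Reactants: 15 5-bromobenzene-1,2,3-triol
Product: 16 5-bromo-1,2,3-tris(benzyloxy)benzene
Conditions: BnBr, K2CO3, DMF, rt, Ar
Reagents that add atoms: benzyl bromide, BrCc1ccccc1
Why: Williamson etherification of the three phenols under argon, giving ring B in the same protecting group as the rest of the molecule.

Step 13
Reactants: 13 (3S,4R)-7-(benzyloxy)-2-bromo-4-[Ar(D)]chroman-3-yl 2,2-dimethylpropanoate; 16 5-bromo-1,2,3-tris(benzyloxy)benzene
Product: 19 (2R,3S,4R)-7-(benzyloxy)-2-[3,4,5-tris(benzyloxy)phenyl]-4-[Ar(D)]chroman-3-yl 2,2-dimethylpropanoate, via aryllithium 17 (not isolated), via arylzinc bromide 18 (not isolated)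
Conditions: 16 (2 equiv), n-BuLi, toluene/n-Bu2O, −20 °C; ZnBr2·LiBr, n-Bu2O, 0 °C; then 13, toluene, 25 → 80 °C
Reagents that add atoms: none
Why: Bromine–lithium exchange and transmetalation give arylzinc 18. Bromide 13 ionises with anchimeric assistance from the C3 pivalate to a cis-fused dioxolenium ion, and the aryl group is transferred to C2 from the opposite face, which is also the face away from the C4 aryl, so C2 should form as (2R), trans to C3–O. The reaction type is the Lewis-acid-free arylation of 2-O-pivaloyl glycosyl bromides with arylzinc reagents to 1,2-trans C-aryl glycosides; the aryl bromide of ring D does not react with an arylzinc in the absence of a transition metal.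

Step 14
Reactants: 19 (2R,3S,4R)-7-(benzyloxy)-2-[3,4,5-tris(benzyloxy)phenyl]-4-[Ar(D)]chroman-3-yl 2,2-dimethylpropanoate
Product: 20 (2R,3S,4R)-7-(benzyloxy)-2-[3,4,5-tris(benzyloxy)phenyl]-4-[Ar(D)]chroman-3-ol
Conditions: DIBAL-H, CH2Cl2, −78 → 0 °C; Rochelle salt
Reagents that add atoms: none
Why: Reductive cleavage of the hindered pivalate, which avoids basic hydrolysis next to a benzylic ether; benzyl ethers are inert and no stereocentre is involved.

Step 15
Reactants: 20 (2R,3S,4R)-7-(benzyloxy)-2-[3,4,5-tris(benzyloxy)phenyl]-4-[Ar(D)]chroman-3-ol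
Product: 21 (2R,3S,4R)-4-[(2R,3S)-3,5,7-trihydroxy-2-(3,4,5-trihydroxyphenyl)chroman-6-yl]-2-(3,4,5-trihydroxyphenyl)chroman-3,7-diol (target)
Conditions: H2 (1 atm), Pd(OH)2/C, Et3N, THF/MeOH, rt; filter under Ar
Reagents that add atoms: none
Why: Catalytic hydrogenolysis removes the ten benzyl ethers and the C8 bromine of ring D in one neutral operation; the amine buffers the hydrogen bromide so that the acid-sensitive interflavan and pyran bonds of the free polyphenol are not exposed to acid.

## Compound list

1 | (+)-gallocatechin, (2R,3S)-2-(3,4,5-trihydroxyphenyl)chroman-3,5,7-triol | Oc1cc(O)c2C[C@H](O)[C@@H](c3cc(O)c(O)c(O)c3)Oc2c1 | starting material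
2 | (2R,3S)-5,7-bis(benzyloxy)-2-[3,4,5-tris(benzyloxy)phenyl]chroman-3-ol | c1ccccc1COc1cc(OCc2ccccc2)c2C[C@H](O)[C@@H](c3cc(OCc4ccccc4)c(OCc4ccccc4)c(OCc4ccccc4)c3)Oc2c1 | intermediate
3 | (2R,3S)-3,5,7-tris(benzyloxy)-2-[3,4,5-tris(benzyloxy)phenyl]chroman | c1ccccc1COc1cc(OCc2ccccc2)c2C[C@H](OCc3ccccc3)[C@@H](c3cc(OCc4ccccc4)c(OCc4ccccc4)c(OCc4ccccc4)c3)Oc2c1 | intermediate
4 | (2R,3S)-3,5,7-tris(benzyloxy)-8-bromo-2-[3,4,5-tris(benzyloxy)phenyl]chroman | c1ccccc1COc1cc(OCc2ccccc2)c2C[C@H](OCc3ccccc3)[C@@H](c3cc(OCc4ccccc4)c(OCc4ccccc4)c(OCc4ccccc4)c3)Oc2c1Br | intermediate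
5 | (2R,3S)-3,5,7-tris(benzyloxy)-8-bromo-2-[3,4,5-tris(benzyloxy)phenyl]chroman-6-carbaldehyde | c1ccccc1COc1c(C=O)c(OCc2ccccc2)c2C[C@H](OCc3ccccc3)[C@@H](c3cc(OCc4ccccc4)c(OCc4ccccc4)c(OCc4ccccc4)c3)Oc2c1Br | intermediate
6 | (formylmethylene)triphenylphosphorane | O=CC=P(c1ccccc1)(c1ccccc1)c1ccccc1 | starting material
7 | (E)-3-[(2R,3S)-3,5,7-tris(benzyloxy)-8-bromo-2-[3,4,5-tris(benzyloxy)phenyl]chroman-6-yl]prop-2-enal | O=C/C=C/c1c(OCc3ccccc3)c(Br)c2c(c1OCc3ccccc3)C[C@H](OCc3ccccc3)[C@@H](c1cc(OCc3ccccc3)c(OCc3ccccc3)c(OCc3ccccc3)c1)O2 | intermediate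
8 | 3-(benzyloxy)phenol | Oc1cccc(OCc2ccccc2)c1 | starting material
9 | (4R)-7-(benzyloxy)-4-[Ar(D)]chroman-2-ol, C2 epimers | c1ccccc1COc1ccc2c(c1)OC(O)C[C@H]2c1c(OCc3ccccc3)c(Br)c2c(c1OCc3ccccc3)C[C@H](OCc3ccccc3)[C@@H](c1cc(OCc3ccccc3)c(OCc3ccccc3)c(OCc3ccccc3)c1)O2 | intermediate
10 | (3S,4R)-7-(benzyloxy)-4-[Ar(D)]-3-[(phenylamino)oxy]chroman-2-ol | c1ccccc1COc1ccc2c(c1)OC(O)[C@@H](ONc3ccccc3)[C@H]2c1c(OCc3ccccc3)c(Br)c2c(c1OCc3ccccc3)C[C@H](OCc3ccccc3)[C@@H](c1cc(OCc3ccccc3)c(OCc3ccccc3)c(OCc3ccccc3)c1)O2 | intermediate
11 | (3S,4R)-7-(benzyloxy)-4-[Ar(D)]chroman-2,3-diol | c1ccccc1COc1ccc2c(c1)OC(O)[C@@H](O)[C@H]2c1c(OCc3ccccc3)c(Br)c2c(c1OCc3ccccc3)C[C@H](OCc3ccccc3)[C@@H](c1cc(OCc3ccccc3)c(OCc3ccccc3)c(OCc3ccccc3)c1)O2 | intermediate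
12 | (3S,4R)-7-(benzyloxy)-4-[Ar(D)]chroman-2,3-diyl bis(2,2-dimethylpropanoate) | c1ccccc1COc1ccc2c(c1)OC(OC(=O)C(C)(C)C)[C@@H](OC(=O)C(C)(C)C)[C@H]2c1c(OCc3ccccc3)c(Br)c2c(c1OCc3ccccc3)C[C@H](OCc3ccccc3)[C@@H](c1cc(OCc3ccccc3)c(OCc3ccccc3)c(OCc3ccccc3)c1)O2 | intermediate
13 | (3S,4R)-7-(benzyloxy)-2-bromo-4-[Ar(D)]chroman-3-yl 2,2-dimethylpropanoate | c1ccccc1COc1ccc2c(c1)OC(Br)[C@@H](OC(=O)C(C)(C)C)[C@H]2c1c(OCc3ccccc3)c(Br)c2c(c1OCc3ccccc3)C[C@H](OCc3ccccc3)[C@@H](c1cc(OCc3ccccc3)c(OCc3ccccc3)c(OCc3ccccc3)c1)O2 | intermediate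
14 | 5-bromo-1,2,3-trimethoxybenzene | COc1cc(Br)cc(OC)c1OC | starting material
15 | 5-bromobenzene-1,2,3-triol | Oc1cc(Br)cc(O)c1O | intermediate
16 | 5-bromo-1,2,3-tris(benzyloxy)benzene | Brc1cc(OCc2ccccc2)c(OCc2ccccc2)c(OCc2ccccc2)c1 | intermediate
17 | [3,4,5-tris(benzyloxy)phenyl]lithium | [Li]c1cc(OCc2ccccc2)c(OCc2ccccc2)c(OCc2ccccc2)c1 | intermediate
18 | [3,4,5-tris(benzyloxy)phenyl]zinc bromide | Br[Zn]c1cc(OCc2ccccc2)c(OCc2ccccc2)c(OCc2ccccc2)c1 | intermediate
19 | (2R,3S,4R)-7-(benzyloxy)-2-[3,4,5-tris(benzyloxy)phenyl]-4-[Ar(D)]chroman-3-yl 2,2-dimethylpropanoate | c1ccccc1COc1ccc2c(c1)O[C@H](c1cc(OCc3ccccc3)c(OCc3ccccc3)c(OCc3ccccc3)c1)[C@@H](OC(=O)C(C)(C)C)[C@H]2c1c(OCc3ccccc3)c(Br)c2c(c1OCc3ccccc3)C[C@H](OCc3ccccc3)[C@@H](c1cc(OCc3ccccc3)c(OCc3ccccc3)c(OCc3ccccc3)c1)O2 | intermediate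
20 | (2R,3S,4R)-7-(benzyloxy)-2-[3,4,5-tris(benzyloxy)phenyl]-4-[Ar(D)]chroman-3-ol | c1ccccc1COc1ccc2c(c1)O[C@H](c1cc(OCc3ccccc3)c(OCc3ccccc3)c(OCc3ccccc3)c1)[C@@H](O)[C@H]2c1c(OCc3ccccc3)c(Br)c2c(c1OCc3ccccc3)C[C@H](OCc3ccccc3)[C@@H](c1cc(OCc3ccccc3)c(OCc3ccccc3)c(OCc3ccccc3)c1)O2 | intermediate
21 | (2R,3S,4R)-4-[(2R,3S)-3,5,7-trihydroxy-2-(3,4,5-trihydroxyphenyl)chroman-6-yl]-2-(3,4,5-trihydroxyphenyl)chroman-3,7-diol | Oc1ccc2c(c1)O[C@H](c1cc(O)c(O)c(O)c1)[C@@H](O)[C@H]2c1c(O)cc2c(c1O)C[C@H](O)[C@@H](c1cc(O)c(O)c(O)c1)O2 | target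

## Step count and least certain steps

Total: 15 steps. Longest linear sequence: 13 steps (from 1 through steps 1–10 and 13–15). The ring B branch (steps 11 and 12) joins in step 13.

**Step 6 (key step).** The most likely failure is low conversion: the iminium ion of 7 is hindered by two ortho benzyloxy groups and deactivated by the electron-rich ring D, while 8 is a weak carbon nucleophile. Attack para to the hydroxyl, which cannot lactolise, and weak facial discrimination are further risks. If only the sense of induction is wrong, the mirror-image catalyst is used. The fallback sets out from aldehyde 5 and returns at 9.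
- Knoevenagel condensation of 5 with Meldrum's acid (pyrrolidinium acetate, toluene) would give the arylidene Meldrum's acid F1, a much stronger acceptor than the enal.
- Yb(OTf)3-catalysed reaction of F1 with 8 (MeNO2, 60–80 °C) is a Friedel–Crafts conjugate addition followed by acylative ring closure with loss of acetone and carbon dioxide. It would give the (4R)-dihydrocoumarin F2 together with its (4S)-epimer F3.
- F2 and F3 are diastereomers because of the lower unit and should be separable by chromatography.
- DIBAL-H at −78 °C would reduce F2 to lactol 9.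
- The price is the loss of catalyst control at C4.

**Step 7.** Three processes may interfere: slow enamine formation because the aldehyde is held as the lactol, a mismatched pairing of D-proline with the C4 centre that lowers facial selectivity, and epimerisation of the α-oxygenated aldehyde. The fallback sets out from 9 and returns at 11.
- Oxidation of 9 with Ag2CO3 on Celite (toluene, reflux) would give the dihydrocoumarin F2 described above.
- Hydroxylation of its potassium enolate (KHMDS, −78 °C) with 3-phenyl-2-(phenylsulfonyl)oxaziridine should occur anti to the C4 aryl and give the trans-hydroxy lactone F4.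
- Tf2O and pyridine would give the triflate F5.
- Displacement with CsOAc (18-crown-6, toluene) inverts C3 and gives the cis-acetate F6.
- Excess DIBAL-H at −78 °C reduces the lactone to the lactol and removes the acetate, which gives 11.

**Step 13.** Possible failures are loss of hydrogen bromide from 13 to a 4H-chromene enol ester, aryl transfer without face control if the crowded dioxolenium ion does not form, and sluggish transfer from zinc. The fallback sets out from 11 and returns at 20.
- Excess [3,4,5-tris(benzyloxy)phenyl]magnesium bromide (from 16, Mg, THF) would add to the open hydroxy-aldehyde form of 11 under chelation control by the C3 magnesium alkoxide and give the syn-diol F7.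
- Mitsunobu cyclisation (PPh3, DIAD, THF, 0 °C) lets the ring A phenol displace the activated benzylic hydroxyl with inversion, which closes ring C with the 2,3-trans relation and gives 20.
- Steps 9, 10, 13 and 14 are bypassed.

**Step 4.** The doubly flanked C6 may fail to react, or the reagent may attack ipso at C8 or on ring E. The fallback sets out from 4 and returns at 5.
- Iodination with N-iodosuccinimide (cat. CF3CO2H, MeCN/CH2Cl2) would give the 6-iodide F8.
- Selective iodine–magnesium exchange with i-PrMgCl·LiCl (THF, −20 → 0 °C) leaves the C8 bromide untouched, and a DMF quench gives 5.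

## Further compounds

F1 | step 6 | 5-{[(2R,3S)-3,5,7-tris(benzyloxy)-8-bromo-2-[3,4,5-tris(benzyloxy)phenyl]chroman-6-yl]methylidene}-2,2-dimethyl-1,3-dioxane-4,6-dione | CC1(C)OC(=O)C(C(=O)O1)=Cc1c(OCc3ccccc3)c(Br)c2c(c1OCc3ccccc3)C[C@H](OCc3ccccc3)[C@@H](c1cc(OCc3ccccc3)c(OCc3ccccc3)c(OCc3ccccc3)c1)O2
F2 | step 6 | (4R)-7-(benzyloxy)-4-[Ar(D)]chroman-2-one | c1ccccc1COc1ccc2c(c1)OC(=O)C[C@H]2c1c(OCc3ccccc3)c(Br)c2c(c1OCc3ccccc3)C[C@H](OCc3ccccc3)[C@@H](c1cc(OCc3ccccc3)c(OCc3ccccc3)c(OCc3ccccc3)c1)O2
F3 | step 6 | (4S)-7-(benzyloxy)-4-[Ar(D)]chroman-2-one | c1ccccc1COc1ccc2c(c1)OC(=O)C[C@@H]2c1c(OCc3ccccc3)c(Br)c2c(c1OCc3ccccc3)C[C@H](OCc3ccccc3)[C@@H](c1cc(OCc3ccccc3)c(OCc3ccccc3)c(OCc3ccccc3)c1)O2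
F4 | step 7 | (3R,4R)-7-(benzyloxy)-3-hydroxy-4-[Ar(D)]chroman-2-one | c1ccccc1COc1ccc2c(c1)OC(=O)[C@H](O)[C@H]2c1c(OCc3ccccc3)c(Br)c2c(c1OCc3ccccc3)C[C@H](OCc3ccccc3)[C@@H](c1cc(OCc3ccccc3)c(OCc3ccccc3)c(OCc3ccccc3)c1)O2
F5 | step 7 | (3R,4R)-7-(benzyloxy)-2-oxo-4-[Ar(D)]chroman-3-yl trifluoromethanesulfonate | c1ccccc1COc1ccc2c(c1)OC(=O)[C@H](OS(=O)(=O)C(F)(F)F)[C@H]2c1c(OCc3ccccc3)c(Br)c2c(c1OCc3ccccc3)C[C@H](OCc3ccccc3)[C@@H](c1cc(OCc3ccccc3)c(OCc3ccccc3)c(OCc3ccccc3)c1)O2
F6 | step 7 | (3S,4R)-7-(benzyloxy)-2-oxo-4-[Ar(D)]chroman-3-yl acetate | c1ccccc1COc1ccc2c(c1)OC(=O)[C@@H](OC(C)=O)[C@H]2c1c(OCc3ccccc3)c(Br)c2c(c1OCc3ccccc3)C[C@H](OCc3ccccc3)[C@@H](c1cc(OCc3ccccc3)c(OCc3ccccc3)c(OCc3ccccc3)c1)O2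
F7 | step 13 | (1S,2S,3R)-3-[4-(benzyloxy)-2-hydroxyphenyl]-3-[Ar(D)]-1-[3,4,5-tris(benzyloxy)phenyl]propane-1,2-diol | Oc1cc(OCc2ccccc2)ccc1[C@H](c1c(OCc3ccccc3)c(Br)c2c(c1OCc3ccccc3)C[C@H](OCc3ccccc3)[C@@H](c1cc(OCc3ccccc3)c(OCc3ccccc3)c(OCc3ccccc3)c1)O2)[C@H](O)[C@@H](O)c1cc(OCc2ccccc2)c(OCc2ccccc2)c(OCc2ccccc2)c1
F8 | step 4 | (2R,3S)-3,5,7-tris(benzyloxy)-8-bromo-6-iodo-2-[3,4,5-tris(benzyloxy)phenyl]chroman | c1ccccc1COc1c(I)c(OCc2ccccc2)c2C[C@H](OCc3ccccc3)[C@@H](c3cc(OCc4ccccc4)c(OCc4ccccc4)c(OCc4ccccc4)c3)Oc2c1Br
A1 | alternative 1 | nona-O-benzyl ether of the target (both C3 hydroxyls free) | c1ccccc1COc1ccc2c(c1)O[C@H](c1cc(OCc3ccccc3)c(OCc3ccccc3)c(OCc3ccccc3)c1)[C@@H](O)[C@H]2c1c(OCc3ccccc3)cc2c(c1OCc3ccccc3)C[C@H](O)[C@@H](c1cc(OCc3ccccc3)c(OCc3ccccc3)c(OCc3ccccc3)c1)O2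
A2 | alternative 1 | open-chain bis(trans-epoxide) with free ring A and ring D phenols (A1 opened at both O1–C2 bonds) | Oc1cc(OCc2ccccc2)ccc1[C@H](c3c(OCc4ccccc4)cc(O)c(C[C@@H]4O[C@H]4c4cc(OCc5ccccc5)c(OCc5ccccc5)c(OCc5ccccc5)c4)c3OCc3ccccc3)[C@@H]1O[C@H]1c1cc(OCc2ccccc2)c(OCc2ccccc2)c(OCc2ccccc2)c1
A3 | alternative 2 | protected target with free 4-hydroxyl on ring E, free lower C3 hydroxyl and silyl ether at the upper C3 | c1ccccc1COc1ccc2c(c1)O[C@H](c1cc(OCc3ccccc3)c(OCc3ccccc3)c(OCc3ccccc3)c1)[C@@H](O[Si](C)(C)C(C)(C)C)[C@H]2c1c(OCc3ccccc3)cc2c(c1OCc3ccccc3)C[C@H](O)[C@@H](c1cc(OCc3ccccc3)c(O)c(OCc3ccccc3)c1)O2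
A4 | alternative 2 | ring F-opened phenol: upper unit bearing a ring D phenol and a 1-aryl-3-(4-hydroxy-3,5-dibenzyloxyphenyl)propan-2-ol chain | c1ccccc1COc1ccc2c(c1)O[C@H](c1cc(OCc3ccccc3)c(OCc3ccccc3)c(OCc3ccccc3)c1)[C@@H](O[Si](C)(C)C(C)(C)C)[C@H]2c1c(OCc3ccccc3)cc(O)c(c1OCc3ccccc3)C[C@H](O)Cc1cc(OCc3ccccc3)c(O)c(OCc3ccccc3)c1
A5 | alternative 2 | para-quinone methide formed from A4 | c1ccccc1COc1ccc2c(c1)O[C@H](c1cc(OCc3ccccc3)c(OCc3ccccc3)c(OCc3ccccc3)c1)[C@@H](O[Si](C)(C)C(C)(C)C)[C@H]2c1c(OCc3ccccc3)cc(O)c(c1OCc3ccccc3)C[C@H](O)C=C1C=C(OCc3ccccc3)C(=O)C(OCc3ccccc3)=C1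
A6 | alternative 3 | protected target with benzyl ethers on the upper unit and methoxymethyl and silyl ethers on the lower unit | c1ccccc1COc1ccc2c(c1)O[C@H](c1cc(OCc3ccccc3)c(OCc3ccccc3)c(OCc3ccccc3)c1)[C@@H](OCc3ccccc3)[C@H]2c1c(OCOC)cc2c(c1OCOC)C[C@H](O[Si](C)(C)C(C)(C)C)[C@@H](c1cc(OCOC)c(OCOC)c(OCOC)c1)O2
A7 | alternative 3 | open-chain bromo alcohol: C2 benzylic alcohol, C3 benzyl ether, C4 bearing ring D and a 2-bromo-4-(benzyloxy)phenyl group | c1ccccc1COc1ccc(c(Br)c1)[C@H](c1c(OCOC)cc2c(c1OCOC)C[C@H](O[Si](C)(C)C(C)(C)C)[C@@H](c1cc(OCOC)c(OCOC)c(OCOC)c1)O2)[C@H](OCc3ccccc3)[C@H](O)c1cc(OCc3ccccc3)c(OCc3ccccc3)c(OCc3ccccc3)c1
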